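**Retrosynthetic overview**

1. Target 17 ⇐ tri-O-benzyl flavanone 16 ⇐ arylboronic acid 13 + 5,7-bis(benzyloxy)chromone 15. One Rh-catalysed asymmetric 1,4-arylation makes the flavanone C2–aryl bond and its (S) centre; the pyranone ring is bought as a chromone.
2. 13 ⇐ cis acid 11 ⇐ planar 1,4-benzodioxine-2-carboxylic acid 10. One carboxyl-directed asymmetric syn-hydrogenation of C2=C3 sets both dioxane centres, cis, in a single event.
3. Dioxine ring of 9/10 ⇐ acyclic 7 by ring-closing C2=C3 olefination. A phosphonoacetate carbanion (the future CH2OH-bearing carbon, on the oxygen para to Br) attacks the aryl vanillate carbonyl (the future aryl-bearing carbon, on the oxygen meta to Br).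
4. Enabling feature: the two vicinal oxygens on C4a and C8a of the benzo ring hold these two carbons 1,6 to each other, and both carbons are oxygen-substituted. The bond can therefore be made at the enediol-diether (alkene) level, and the flat dioxine gives cis automatically on hydrogenation.
5. 7 ⇐ 5-bromosalicylaldehyde 1 (Rh-carbene O–H insertion, Dakin-type oxidation, esterification with O-benzylvanillic acid 6). Ring order: benzo ring bought, dioxine ring closed in step 4, chromanone ring attached in step 10.

Key step: step 4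

Assumption: the sense of induction of the chiral Ir catalyst (step 6) and Rh catalyst (step 10) is taken by analogy with simpler substrates; the ligand antipode is chosen so that the products drawn below are obtained.

**Route**

Step 1
Reactants: 1 5-bromo-2-hydroxybenzaldehyde; 2 ethyl diazo(diethoxyphosphoryl)acetate
Product: 3 ethyl 2-(4-bromo-2-formylphenoxy)-2-(diethoxyphosphoryl)acetate (racemic)
Conditions: Rh2(OAc)4 (2 mol%), toluene, 90 °C, slow addition of 2
Reagents that add atoms: none
Why: Rh-carbene O–H insertion of a phenol into a diazophosphonoacetate is an established route to α-aryloxy phosphonoacetates and should outrun attack of the carbene on the aldehyde; the new centre is racemic and is erased in step 4.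

Step 2
Reactants: 3 ethyl 2-(4-bromo-2-formylphenoxy)-2-(diethoxyphosphoryl)acetate
Product: 5 ethyl 2-(4-bromo-2-hydroxyphenoxy)-2-(diethoxyphosphoryl)acetate (racemic), via aryl formate 4 (not isolated)
Conditions: mCPBA, CH2Cl2, 0 °C to rt; then Et3N (cat.), EtOH, 0 °C
Reagents that add atoms: mCPBA, O=C(OO)c1cccc(Cl)c1
Why: Baeyer–Villiger (Dakin-type) oxidation of an ortho-alkoxybenzaldehyde proceeds with aryl migration, and ethanolysis of the labile aryl formate should unmask the oxygen meta to bromine without touching the ethyl ester.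

Step 3
Reactants: 5 ethyl 2-(4-bromo-2-hydroxyphenoxy)-2-(diethoxyphosphoryl)acetate; 6 4-(benzyloxy)-3-methoxybenzoic acid
Product: 7 5-bromo-2-[1-(diethoxyphosphoryl)-2-ethoxy-2-oxoethoxy]phenyl 4-(benzyloxy)-3-methoxybenzoate (racemic)
Conditions: DCC, DMAP (cat.), CH2Cl2, 0 °C to rt
Reagents that add atoms: none
Why: Steglich esterification of a phenol is mild enough to leave the acidic phosphonoacetate CH untouched and places the aroyl carbon on the second catechol oxygen.

Step 4
Reactants: 7 5-bromo-2-[1-(diethoxyphosphoryl)-2-ethoxy-2-oxoethoxy]phenyl 4-(benzyloxy)-3-methoxybenzoate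
Product: 9 ethyl 6-bromo-3-[4-(benzyloxy)-3-methoxyphenyl]-1,4-benzodioxine-2-carboxylate, via cyclic sodium β-oxidophosphonate 8 (not isolated)
Conditions: NaH (1.05 equiv), THF, 0 °C then 60 °C
Reagents that add atoms: none
Why: Proposed new method: NaH deprotonates the phosphonoacetate CH, and the stabilised carbanion adds to the neighbouring aryl ester carbonyl to give the cyclic β-oxidophosphonate 8, which closes to an oxaphosphetane and loses diethyl phosphate to leave the C2=C3 double bond. The closest known reaction types are the intramolecular Wittig olefination of aryl esters by ortho-tethered phosphorus ylides (benzofuran synthesis) and the Rh-carbene O–H insertion/intramolecular Horner–Wadsworth–Emmons sequence that makes 2-alkoxycarbonyl cyclic enol ethers from hydroxy ketones; a phosphonate carbanion olefinating an ester carbonyl to close a 1,4-benzodioxine has not been shown. The one ring closed is the dioxine ring, by C–C bond formation in the 6-exo-trig mode (carbanion onto an exocyclic C=O), followed by syn elimination within the ring. No stereocentre is made here: the step deliberately delivers a planar, tetrasubstituted enediol diether so that both dioxane centres can be set cis in the single hydrogenation of step 6. The selectivity needed is olefination over O-to-C aroyl transfer and over phosphoryl transfer to oxygen; the aryl ester is the only carbonyl within six-membered reach and is activated by its phenoxide leaving group, and because the attacking carbon carries no second hydrogen, ring opening of 8 to the aryl ketone cannot be locked in as an enolate and stays reversible. Only the diastereomer of 8 with oxide and phosphorus cis can eliminate, and the open/closed equilibrium should feed it until the irreversible loss of phosphate has drained the system.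

Step 5
Reactants: 9 ethyl 6-bromo-3-[4-(benzyloxy)-3-methoxyphenyl]-1,4-benzodioxine-2-carboxylate
Product: 10 6-bromo-3-[4-(benzyloxy)-3-methoxyphenyl]-1,4-benzodioxine-2-carboxylic acid
Conditions: LiOH·H2O, THF/H2O, rt; then 1 M HCl
Reagents that add atoms: lithium hydroxide, [Li+].[OH-]
Why: Saponification of the conjugated ethyl ester gives the free acid that the directed hydrogenation needs; aryl bromide, benzyl ether and the enediol diether should tolerate cold aqueous hydroxide.

Step 6
Reactants: 10 6-bromo-3-[4-(benzyloxy)-3-methoxyphenyl]-1,4-benzodioxine-2-carboxylic acid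
Product: 11 (2S,3S)-6-bromo-3-[4-(benzyloxy)-3-methoxyphenyl]-2,3-dihydro-1,4-benzodioxine-2-carboxylic acid (cis)
Conditions: [Ir(cod)(SIPHOX)]BArF (1 mol%, chiral spiro phosphine–oxazoline ligand), H2 (6 atm), Et3N (0.5 equiv), MeOH, 45 °C
Reagents that add atoms: none
Why: Ir-catalysed carboxyl-directed asymmetric hydrogenation of α-aryloxy-α,β-unsaturated acids, tetrasubstituted ones included, adds both hydrogens syn to one face of C2=C3, so aryl and carboxyl must end up cis, while the chiral P,N ligand selects the face that gives (2S,3S).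

Step 7
Reactants: 11 (2S,3S)-6-bromo-3-[4-(benzyloxy)-3-methoxyphenyl]-2,3-dihydro-1,4-benzodioxine-2-carboxylic acid
Product: 12 [(2R,3S)-6-bromo-3-[4-(benzyloxy)-3-methoxyphenyl]-2,3-dihydro-1,4-benzodioxin-2-yl]methanol (cis)
Conditions: BH3·THF, THF, 0 °C to rt; MeOH quench
Reagents that add atoms: none
Why: Chemoselective borane reduction of a carboxylic acid proceeds without base, so the α-centre is not epimerised (the descriptor changes from S to R only through the priority rules).

Step 8
Reactants: 12 [(2R,3S)-6-bromo-3-[4-(benzyloxy)-3-methoxyphenyl]-2,3-dihydro-1,4-benzodioxin-2-yl]methanol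
Product: 13 [(2R,3S)-3-[4-(benzyloxy)-3-methoxyphenyl]-2-(hydroxymethyl)-2,3-dihydro-1,4-benzodioxin-6-yl]boronic acid
Conditions: B2(OH)4, PdCl(XPhos)(2'-aminobiphenyl-2-yl) precatalyst (2 mol%), XPhos, KOAc, EtOH, 80 °C
Reagents that add atoms: tetrahydroxydiboron, OB(O)B(O)O
Why: Pd-catalysed Miyaura-type borylation of an aryl bromide with tetrahydroxydiboron gives the boronic acid directly under weakly basic conditions that tolerate the free alcohol and leave both stereocentres untouched.

Step 9
Reactants: 14 5,7-dihydroxy-4H-chromen-4-one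
Product: 15 5,7-bis(benzyloxy)-4H-chromen-4-one
Conditions: BnBr (2.5 equiv), K2CO3, DMF, 70 °C
Reagents that add atoms: benzyl bromide, BrCc1ccccc1
Why: Williamson etherification with excess benzyl bromide and warming should also alkylate the hydrogen-bonded 5-OH, removing the acidic phenols that would otherwise quench the aryl–Rh species in step 10.

Step 10
Reactants: 13 [(2R,3S)-3-[4-(benzyloxy)-3-methoxyphenyl]-2-(hydroxymethyl)-2,3-dihydro-1,4-benzodioxin-6-yl]boronic acid; 15 5,7-bis(benzyloxy)-4H-chromen-4-one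
Product: 16 (2S)-5,7-bis(benzyloxy)-2-[(2R,3S)-3-[4-(benzyloxy)-3-methoxyphenyl]-2-(hydroxymethyl)-2,3-dihydro-1,4-benzodioxin-6-yl]-2,3-dihydro-4H-chromen-4-one
Conditions: [Rh(OH)(cod)]2 (2.5 mol%), (S)-MeO-F12-BIPHEP (6 mol%), toluene/H2O 10:1, 30 °C
Reagents that add atoms: none
Why: In the Hayashi–Miyaura Rh-catalysed asymmetric 1,4-addition of an arylboronic acid to a chromone, the aryl–Rh species with the chiral bisphosphine adds to one enantioface of the pyranone C2=C3 bond, setting the (2S) centre under catalyst control; the remote dioxane centres should have no influence.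

Step 11
Reactants: 16 (2S)-5,7-bis(benzyloxy)-2-[(2R,3S)-3-[4-(benzyloxy)-3-methoxyphenyl]-2-(hydroxymethyl)-2,3-dihydro-1,4-benzodioxin-6-yl]-2,3-dihydro-4H-chromen-4-one
Product: 17 isocisilandrin, (2S)-5,7-dihydroxy-2-[(2R,3S)-3-(4-hydroxy-3-methoxyphenyl)-2-(hydroxymethyl)-2,3-dihydro-1,4-benzodioxin-6-yl]-2,3-dihydro-4H-chromen-4-one
Conditions: H2 (1 atm), 10% Pd/C, EtOAc/MeOH, rt, stopped at full debenzylation
Reagents that add atoms: none
Why: Hydrogenolysis of the three phenolic benzyl ethers under neutral conditions avoids the base that would epimerise the flavanone centre and the strong acid that could ionise the benzylic dioxane C–O bond; O-benzyl ethers should cleave well before the ring benzylic C–O bonds.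

**Compound list**

1 | 5-bromo-2-hydroxybenzaldehyde | O=Cc1cc(Br)ccc1O | starting material
2 | ethyl diazo(diethoxyphosphoryl)acetate | CCOC(=O)C(=[N+]=[N-])P(=O)(OCC)OCC | starting material
3 | ethyl 2-(4-bromo-2-formylphenoxy)-2-(diethoxyphosphoryl)acetate (racemic) | CCOC(=O)C(Oc1ccc(Br)cc1C=O)P(=O)(OCC)OCC | intermediate
4 | ethyl 2-[4-bromo-2-(formyloxy)phenoxy]-2-(diethoxyphosphoryl)acetate (racemic, not isolated) | CCOC(=O)C(Oc1ccc(Br)cc1OC=O)P(=O)(OCC)OCC | intermediate
5 | ethyl 2-(4-bromo-2-hydroxyphenoxy)-2-(diethoxyphosphoryl)acetate (racemic) | CCOC(=O)C(Oc1ccc(Br)cc1O)P(=O)(OCC)OCC | intermediate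
6 | 4-(benzyloxy)-3-methoxybenzoic acid | COc1cc(C(=O)O)ccc1OCc1ccccc1 | starting material
7 | 5-bromo-2-[1-(diethoxyphosphoryl)-2-ethoxy-2-oxoethoxy]phenyl 4-(benzyloxy)-3-methoxybenzoate (racemic) | CCOC(=O)C(Oc1ccc(Br)cc1OC(=O)c1ccc(OCc2ccccc2)c(OC)c1)P(=O)(OCC)OCC | intermediate
8 | sodium 2-[4-(benzyloxy)-3-methoxyphenyl]-7-bromo-3-(diethoxyphosphoryl)-3-(ethoxycarbonyl)-2,3-dihydro-1,4-benzodioxin-2-olate (diastereomer mixture, not isolated) | CCOC(=O)C1(P(=O)(OCC)OCC)Oc2ccc(Br)cc2OC1([O-])c1ccc(OCc2ccccc2)c(OC)c1.[Na+] | intermediate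
9 | ethyl 6-bromo-3-[4-(benzyloxy)-3-methoxyphenyl]-1,4-benzodioxine-2-carboxylate | CCOC(=O)C1=C(c2ccc(OCc3ccccc3)c(OC)c2)Oc2cc(Br)ccc2O1 | intermediate
10 | 6-bromo-3-[4-(benzyloxy)-3-methoxyphenyl]-1,4-benzodioxine-2-carboxylic acid | OC(=O)C1=C(c2ccc(OCc3ccccc3)c(OC)c2)Oc2cc(Br)ccc2O1 | intermediate
11 | (2S,3S)-6-bromo-3-[4-(benzyloxy)-3-methoxyphenyl]-2,3-dihydro-1,4-benzodioxine-2-carboxylic acid (cis) | COc1cc([C@@H]2Oc3cc(Br)ccc3O[C@@H]2C(=O)O)ccc1OCc1ccccc1 | intermediate
12 | [(2R,3S)-6-bromo-3-[4-(benzyloxy)-3-methoxyphenyl]-2,3-dihydro-1,4-benzodioxin-2-yl]methanol (cis) | COc1cc([C@@H]2Oc3cc(Br)ccc3O[C@@H]2CO)ccc1OCc1ccccc1 | intermediate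
13 | [(2R,3S)-3-[4-(benzyloxy)-3-methoxyphenyl]-2-(hydroxymethyl)-2,3-dihydro-1,4-benzodioxin-6-yl]boronic acid | COc1cc([C@@H]2Oc3cc(B(O)O)ccc3O[C@@H]2CO)ccc1OCc1ccccc1 | intermediate
14 | 5,7-dihydroxy-4H-chromen-4-one | O=c1ccoc2cc(O)cc(O)c12 | starting material
15 | 5,7-bis(benzyloxy)-4H-chromen-4-one | O=c1ccoc2cc(OCc3ccccc3)cc(OCc3ccccc3)c12 | intermediate
16 | (2S)-5,7-bis(benzyloxy)-2-[(2R,3S)-3-[4-(benzyloxy)-3-methoxyphenyl]-2-(hydroxymethyl)-2,3-dihydro-1,4-benzodioxin-6-yl]-2,3-dihydro-4H-chromen-4-one | COc1cc([C@@H]2Oc3cc([C@@H]4CC(=O)c5c(OCc6ccccc6)cc(OCc6ccccc6)cc5O4)ccc3O[C@@H]2CO)ccc1OCc1ccccc1 | intermediate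
17 | isocisilandrin, (2S)-5,7-dihydroxy-2-[(2R,3S)-3-(4-hydroxy-3-methoxyphenyl)-2-(hydroxymethyl)-2,3-dihydro-1,4-benzodioxin-6-yl]-2,3-dihydro-4H-chromen-4-one | COc1cc([C@@H]2Oc3cc([C@@H]4CC(=O)c5c(O)cc(O)cc5O4)ccc3O[C@@H]2CO)ccc1O | target

**Step count and risks**

Total steps: 11. Longest linear sequence: 10 steps (steps 1–8, 10, 11); step 9 prepares the chromone partner.

Steps most likely to fail:

Step 4 (Proposed new method). The tetrahedral adduct may collapse by O-to-C aroyl transfer and then lose the phosphoryl group to the liberated phenoxide before olefination, or the carbanion may fail to add to the electron-rich aryl ester at all. The fallback uses known chemistry, sets out from 1 and returns at 9. Alkylation of 1 with ethyl bromoacetate (K2CO3, acetone, rt) would give ethyl 2-(4-bromo-2-formylphenoxy)acetate F1. Baeyer–Villiger oxidation (mCPBA) would give the aryl formate ethyl 2-[4-bromo-2-(formyloxy)phenoxy]acetate F2, and ethanolysis would give ethyl 2-(4-bromo-2-hydroxyphenoxy)acetate F3. Steglich esterification with 6 would give 5-bromo-2-(2-ethoxy-2-oxoethoxy)phenyl 4-(benzyloxy)-3-methoxybenzoate F4. LiHMDS (THF, −78 °C) should induce a Baker–Venkataraman-type O-to-C aroyl transfer to ethyl 3-[4-(benzyloxy)-3-methoxyphenyl]-2-(4-bromo-2-hydroxyphenoxy)-3-oxopropanoate F5, which equilibrates with its cyclic hemiketal. Acid-catalysed cyclodehydration (TsOH, toluene, water separator), the classical entry to 2-aryl-1,4-benzodioxines, would then give 9.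

Step 6. Hydrogenation of the push–pull tetrasubstituted alkene may be slow, or the face selection may be poor. The fallback separates reduction from enantioselection, sets out from 10 and returns at 11. Syn-hydrogenation with the achiral complex [Ir(cod)(PCy3)(py)]PF6 (H2, CH2Cl2) would give the racemic cis acid rac-(2S,3S)-6-bromo-3-[4-(benzyloxy)-3-methoxyphenyl]-2,3-dihydro-1,4-benzodioxine-2-carboxylic acid F6. Classical resolution by crystallisation would give the 1-phenylethylammonium (2S,3S)-carboxylate F7 (the enantiomer of the amine is chosen so that this diastereomeric salt is the less soluble one), and acidification would release 11.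

Step 10. Protodeboronation of 13 may outrun insertion into the deactivated 5,7-dioxygenated chromone, or the facial selectivity on the chiral boronic acid may be poor. The fallback separates C–C bond formation from stereocontrol, sets out from 13 and 15 and returns at 16. Pd(OCOCF3)2-catalysed oxidative conjugate arylation/dehydrogenation of 15 with 13 would give the flavone 5,7-bis(benzyloxy)-2-[(2R,3S)-3-[4-(benzyloxy)-3-methoxyphenyl]-2-(hydroxymethyl)-2,3-dihydro-1,4-benzodioxin-6-yl]-4H-chromen-4-one F8. Asymmetric hydrogenation of the pyranone with a chiral Ru–NHC catalyst ([Ru(cod)(2-methylallyl)2], SINpEt·HBF4, KOt-Bu, H2) would give the (2S)-flavan-4-ol F9 (C4 configuration immaterial). MnO2 oxidation of the benzylic secondary alcohol, leaving the primary alcohol, would give 16.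

Further compounds

F1 | step 4 | ethyl 2-(4-bromo-2-formylphenoxy)acetate | CCOC(=O)COc1ccc(Br)cc1C=O
F2 | step 4 | ethyl 2-[4-bromo-2-(formyloxy)phenoxy]acetate | CCOC(=O)COc1ccc(Br)cc1OC=O
F3 | step 4 | ethyl 2-(4-bromo-2-hydroxyphenoxy)acetate | CCOC(=O)COc1ccc(Br)cc1O
F4 | step 4 | 5-bromo-2-(2-ethoxy-2-oxoethoxy)phenyl 4-(benzyloxy)-3-methoxybenzoate | CCOC(=O)COc1ccc(Br)cc1OC(=O)c1ccc(OCc2ccccc2)c(OC)c1
F5 | step 4 | ethyl 3-[4-(benzyloxy)-3-methoxyphenyl]-2-(4-bromo-2-hydroxyphenoxy)-3-oxopropanoate (racemic) | CCOC(=O)C(Oc1ccc(Br)cc1O)C(=O)c1ccc(OCc2ccccc2)c(OC)c1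
F6 | step 6 | racemic cis-6-bromo-3-[4-(benzyloxy)-3-methoxyphenyl]-2,3-dihydro-1,4-benzodioxine-2-carboxylic acid (both enantiomers shown) | COc1cc([C@@H]2Oc3cc(Br)ccc3O[C@@H]2C(=O)O)ccc1OCc1ccccc1.COc1cc([C@H]2Oc3cc(Br)ccc3O[C@H]2C(=O)O)ccc1OCc1ccccc1
F7 | step 6 | 1-phenylethylammonium (2S,3S)-6-bromo-3-[4-(benzyloxy)-3-methoxyphenyl]-2,3-dihydro-1,4-benzodioxine-2-carboxylate (one amine enantiomer, its stereocentre left unspecified in the SMILES) | COc1cc([C@@H]2Oc3cc(Br)ccc3O[C@@H]2C(=O)[O-])ccc1OCc1ccccc1.CC([NH3+])c1ccccc1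
F8 | step 10 | 5,7-bis(benzyloxy)-2-[(2R,3S)-3-[4-(benzyloxy)-3-methoxyphenyl]-2-(hydroxymethyl)-2,3-dihydro-1,4-benzodioxin-6-yl]-4H-chromen-4-one | COc1cc([C@@H]2Oc3cc(-c4cc(=O)c5c(OCc6ccccc6)cc(OCc6ccccc6)cc5o4)ccc3O[C@@H]2CO)ccc1OCc1ccccc1
F9 | step 10 | (2S)-5,7-bis(benzyloxy)-2-[(2R,3S)-3-[4-(benzyloxy)-3-methoxyphenyl]-2-(hydroxymethyl)-2,3-dihydro-1,4-benzodioxin-6-yl]-3,4-dihydro-2H-chromen-4-ol (C4 epimers) | COc1cc([C@@H]2Oc3cc([C@@H]4CC(O)c5c(OCc6ccccc6)cc(OCc6ccccc6)cc5O4)ccc3O[C@@H]2CO)ccc1OCc1ccccc1
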